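**Assumption:** the target has no stereocentre and no C=C bond, so "single enantiomer" means the compound as drawn. The C3 carbinol centre created in step 2 is made racemic on purpose and erased in steps 3–4.

## Retrosynthetic overview

1. The saturated C24 chain comes from hydrogenation of 2-phenylethyl (E)-tetracos-2-enoate, which comes from dehydration of the β-hydroxy ester.
2. Key disconnection C2–C3: intermolecular aldol addition of the lithium enolate of 2-phenylethyl acetate (C1–C2 plus the complete ester) to docosanal (C3–C24).
3. Docosanal comes from oxidation of cheap 1-docosanol (behenyl alcohol).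
4. No ring is formed: the only ring, the benzene ring, arrives intact in commercial 2-phenylethyl acetate.

## Route

Step 1
Reactants: 1 1-docosanol
Product: 2 docosanal
Conditions: IBX (2 equiv), EtOAc, 80 °C, 3 h; filter, concentrate; use promptly under Ar
Reagents that add atoms: none
Why: IBX oxidation in hot EtOAc dissolves the waxy alcohol, stops at the aldehyde because no water is present for over-oxidation, and the insoluble iodine by-product is removed by filtration.

Step 2
Reactants: 3 2-phenylethyl acetate; 2 docosanal
Product: 6 rac-2-phenylethyl 3-hydroxytetracosanoate, via lithium enolate of 2-phenylethyl acetate 4 (not isolated), via lithium 3-alkoxide of 2-phenylethyl 3-hydroxytetracosanoate 5 (not isolated)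
Conditions: LDA (1.15 equiv, commercial solution), THF, −78 °C, 3 (1.2 equiv), 30 min; then 2 (1.0 equiv) in THF, slow addition, −78 °C, 1 h; sat. aq. NH4Cl
Reagents that add atoms: none
Why: Intermolecular aldol addition of a preformed lithium ester enolate to an unhindered aliphatic aldehyde is fast and irreversible at −78 °C and forms the C2–C3 bond, and the new C3 centre is left racemic because it is removed later.

Step 3
Reactants: 6 rac-2-phenylethyl 3-hydroxytetracosanoate
Product: 8 2-phenylethyl (E)-tetracos-2-enoate, via rac-2-phenylethyl 3-(methanesulfonyloxy)tetracosanoate 7 (not isolated)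
Conditions: MsCl (1.5 equiv), Et3N (3 equiv), CH2Cl2, 0 °C to rt; then DBU (2 equiv), rt
Reagents that add atoms: none
Why: Mesylation followed by DBU-mediated E1cB elimination of the β-mesyloxy ester gives the conjugated E-enoate, and any Z or β,γ isomer converges to the same product in step 4.

Step 4
Reactants: 8 2-phenylethyl (E)-tetracos-2-enoate
Product: 9 2-phenylethyl tetracosanoate
Conditions: H2 (1 atm), 10% Pd/C, EtOAc/THF, rt to 35 °C; filter through Celite, recrystallise from acetone
Reagents that add atoms: none
Why: Heterogeneous catalytic hydrogenation of the conjugated alkene is a clean addition with no co-product, and the homobenzylic (not benzylic) ester C–O bond and the arene are inert to Pd/C at 1 atm.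

## Compound list

1 | 1-docosanol (behenyl alcohol) | CCCCCCCCCCCCCCCCCCCCCCO | starting material
2 | docosanal | CCCCCCCCCCCCCCCCCCCCCC=O | intermediate
3 | 2-phenylethyl acetate | CC(=O)OCCc1ccccc1 | starting material
4 | lithium enolate of 2-phenylethyl acetate | C=C(O[Li])OCCc1ccccc1 | intermediate
5 | lithium 3-alkoxide of 2-phenylethyl 3-hydroxytetracosanoate (racemic at C3) | CCCCCCCCCCCCCCCCCCCCCC(O[Li])CC(=O)OCCc1ccccc1 | intermediate
6 | rac-2-phenylethyl 3-hydroxytetracosanoate | CCCCCCCCCCCCCCCCCCCCCC(O)CC(=O)OCCc1ccccc1 | intermediate
7 | rac-2-phenylethyl 3-(methanesulfonyloxy)tetracosanoate | CCCCCCCCCCCCCCCCCCCCCC(OS(C)(=O)=O)CC(=O)OCCc1ccccc1 | intermediate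
8 | 2-phenylethyl (E)-tetracos-2-enoate | CCCCCCCCCCCCCCCCCCCCC/C=C/C(=O)OCCc1ccccc1 | intermediate
9 | 2-phenylethyl tetracosanoate (achiral) | CCCCCCCCCCCCCCCCCCCCCCCC(=O)OCCc1ccccc1 | target

## Summary

Total step count: 4
Longest linear sequence: 4 steps (1 → 2 → 6 → 8 → 9)

## Steps most likely to fail, with fallbacks

**Step 2 (aldol addition).** Docosanal may precipitate from THF at −78 °C or be enolised by the basic lithium enolate, giving incomplete conversion or self-aldol. The fallback sets out from 2 and comes back to the route at 6, using a Reformatsky reaction under warm, essentially neutral conditions. 2-Phenylethanol is acylated with bromoacetyl bromide (pyridine, CH2Cl2, 0 °C) to give 2-phenylethyl bromoacetate F1. F1 and 2 are added together to TMSCl-activated zinc dust in THF at 45–65 °C, where the aldehyde is fully dissolved. Zinc insertion gives the bromozinc enolate of 2-phenylethyl acetate F2, which adds to 2 to give the bromozinc 3-alkoxide of 2-phenylethyl 3-hydroxytetracosanoate F3. Work-up with cold dilute HCl releases 6.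

**Step 3 (mesylation and elimination).** The β-hydroxy ester could undergo retro-aldol cleavage under amine base, or the elimination could stall. The fallback sets out from 6 and comes back at the target 9, bypassing 8 and step 4, by Barton–McCombie deoxygenation instead of elimination and hydrogenation. Compound 6 is treated with phenyl chlorothionoformate (DMAP, pyridine, CH2Cl2, rt) to give rac-2-phenylethyl 3-[(phenoxycarbonothioyl)oxy]tetracosanoate F4. Radical reduction of F4 with Bu3SnH and AIBN in toluene at 100 °C replaces the C3–O bond by C–H and gives 9 directly. Any enoate 8 formed by thermal elimination is simply carried through step 4.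

**Step 1 (oxidation to the aldehyde).** Docosanal is waxy, autoxidises and oligomerises on storage, so it may not be obtained pure enough for the enolate chemistry. The fallback sets out from 1 and comes back at 6, avoiding the aldehyde by forming the same C2–C3 bond at the acid oxidation level. Compound 1 is oxidised fully by Jones oxidation (CrO3, H2SO4, acetone, 30 °C) to docosanoic acid F5. SOCl2 (cat. DMF, toluene, 70 °C) converts F5 into docosanoyl chloride F6. F6 is added at −78 °C to 2.1 equiv of the lithium enolate 4 (from 3 and LDA, THF), a crossed Claisen-type C-acylation, to give 2-phenylethyl 3-oxotetracosanoate F7. NaBH4 (THF/EtOH, 0 °C) reduces only the ketone of F7 and gives 6.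

## Further compounds

F1 | step 2 | 2-phenylethyl bromoacetate | BrCC(=O)OCCc1ccccc1
F2 | step 2 | bromozinc enolate of 2-phenylethyl acetate (Reformatsky reagent) | Br[Zn]CC(=O)OCCc1ccccc1
F3 | step 2 | bromozinc 3-alkoxide of 2-phenylethyl 3-hydroxytetracosanoate (racemic at C3) | CCCCCCCCCCCCCCCCCCCCCC(O[Zn]Br)CC(=O)OCCc1ccccc1
F4 | step 3 | rac-2-phenylethyl 3-[(phenoxycarbonothioyl)oxy]tetracosanoate | CCCCCCCCCCCCCCCCCCCCCC(OC(=S)Oc1ccccc1)CC(=O)OCCc1ccccc1
F5 | step 1 | docosanoic acid | CCCCCCCCCCCCCCCCCCCCCC(=O)O
F6 | step 1 | docosanoyl chloride | CCCCCCCCCCCCCCCCCCCCCC(=O)Cl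
F7 | step 1 | 2-phenylethyl 3-oxotetracosanoate | CCCCCCCCCCCCCCCCCCCCCC(=O)CC(=O)OCCc1ccccc1
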